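**Strategy.** The symmetrical diarylmethane is disconnected through both arenes at once, around the future bridge carbon. In each ring (C1 on the bridge, Br on C2 and C3, OH on C4 and C5, H on C6) the contiguous O5–O4–Br3 triad corresponds to a 3-bromo-4-methoxyfuran, the furan oxygen ending up as the C5 hydroxyl. A two-directional Diels–Alder reaction of this furan with both alkynes of penta-1,4-diyn-3-one forms C1–C2 and C5–C6 of each ring, and acid isomerises the two oxa-bridged adducts to a bis-phenolic benzophenone in the same flask. The precursor is thus the cross-conjugated diynone plus two furans. Ketone reduction, bromination at C2 and demethylation complete the target.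

Key step: step 4

Remark: the oxa-bridged cycloadducts of the key step are transient mixtures of bridgehead stereoisomers whose stereocentres vanish on aromatisation, so their SMILES carry no configuration; the target is achiral.

Step 1
Reactants: 1 3,4-dibromofuran
Product: 2 3-bromo-4-methoxyfuran
Conditions: NaOMe (1.2 equiv), CuBr (10 mol%), MeOH–DMF, 95 °C, stopped at the mono-ether; distilled, stored cold over K2CO3
Reagents that add atoms: sodium methoxide, C[O-].[Na+]
Why: Ullmann-type copper-catalysed C–O coupling of a heteroaryl bromide with methoxide; the first methoxy group makes the ring electron-rich and slows the second substitution, so limiting methoxide and conversion should stop the reaction at the mono-ether.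

Step 2
Reactants: 3 ethynylmagnesium bromide (2.2 equiv); 4 ethyl formate
Product: 5 penta-1,4-diyn-3-ol
Conditions: THF, 0 °C → rt; aq NH4Cl
Reagents that add atoms: none
Why: Twofold Grignard addition to a formate ester, in which the propynal formed by the first addition is more electrophilic than the ester and takes up the second alkynyl group to give the symmetrical secondary carbinol.

Step 3
Reactants: 5 penta-1,4-diyn-3-ol
Product: 6 penta-1,4-diyn-3-one
Conditions: activated MnO2 (15 equiv), CH2Cl2, 0 °C → rt; filtered through Celite, cold solution used directly and never concentrated to dryness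
Reagents that add atoms: none
Why: Heterogeneous MnO2 oxidation of an activated, doubly propargylic secondary alcohol, which stops at the ketone and needs only filtration, so the sensitive diynone is obtained as a solution ready for the next step.

Step 4
Reactants: 6 penta-1,4-diyn-3-one; 2 3-bromo-4-methoxyfuran (2.5 equiv)
Product: 9 bis(3-bromo-5-hydroxy-4-methoxyphenyl)methanone, via mono-cycloadduct ynone 7 (not isolated), via bis-cycloadduct ketone 8 (not isolated)
Conditions: CH2Cl2, 0 °C → 35 °C; then anhydrous TsOH (20 mol%), rt
Reagents that add atoms: none
Why: Each alkyne of the diynone, activated by the shared carbonyl, reacts with one furan in an asynchronous normal-electron-demand (4+2) cycloaddition, and the closest known reaction type is the furan–alkynone (or propiolate) Diels–Alder reaction followed by acid-promoted isomerisation of the 7-oxanorbornadiene to a phenol. Both six-membered rings close by intermolecular cycloaddition, one after the other, each creating the C1–C2 and C5–C6 bonds, and the mono-adduct 7 still holds an ynone for the second addition. The orientation needed joins the furan α-carbon beside OMe (the nucleophilic enol-ether β-position) to the unsubstituted alkyne terminus (the electrophilic β-carbon of the ynone), a matched donor–acceptor pairing that places the carbonyl para to OMe. With TsOH the protonated oxygen bridge breaks at the bridgehead adjoining the brominated carbon, since only that ionisation relays the charge to the methoxy carbon as an oxocarbenium ion whereas the other would place it on the acyl-bearing carbon, and the remaining bridgehead then loses its proton so that the furan oxygen becomes the C5 hydroxyl. The bridgehead stereocentres of 7 and 8 are formed without control and vanish on aromatisation, so the step needs regiocontrol only. Anhydrous acid is added only after both cycloadditions are complete, so that ring opening outruns hydrolysis of the bromo enol ether and the remaining furan is not destroyed prematurely.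

Step 5
Reactants: 9 bis(3-bromo-5-hydroxy-4-methoxyphenyl)methanone
Product: 10 5,5'-methylenebis(3-bromo-2-methoxyphenol)
Conditions: Et3SiH (4 equiv), CF3CO2H, rt → 50 °C
Reagents that add atoms: none
Why: Ionic hydrogenation, in which the protonated diaryl ketone accepts hydride from the silane, the benzhydrol ionises to a diarylmethyl cation stabilised by the two para-methoxy groups and is reduced again, while aryl bromides and free phenols are inert to the reagent pair.

Step 6
Reactants: 10 5,5'-methylenebis(3-bromo-2-methoxyphenol)
Product: 11 5,5'-methylenebis(3,4-dibromo-2-methoxyphenol)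
Conditions: NBS (2.05 equiv), MeCN, −20 → 0 °C, dark
Reagents that add atoms: N-bromosuccinimide, O=C1CCC(=O)N1Br
Why: Electrophilic aromatic bromination directed by the free phenol, in which C2 is para and C6 ortho to the C5 hydroxyl and NBS in MeCN at low temperature is a para-selective protocol for phenols, while the C4 methoxy group is twisted between two ortho substituents and has its para position blocked by the bridge.

Step 7
Reactants: 11 5,5'-methylenebis(3,4-dibromo-2-methoxyphenol)
Product: 12 5,5'-methylenebis(3,4-dibromobenzene-1,2-diol), the target
Conditions: BBr3 (6 equiv), CH2Cl2, −78 °C → rt; then H2O, 0 °C, under argon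
Reagents that add atoms: none
Why: Lewis-acid ether cleavage, in which BBr3 coordinates each aryl methyl ether oxygen and bromide attacks the methyl group in an SN2 step, and aqueous work-up hydrolyses the aryl borates to the bis-catechol without touching the C–Br bonds or the diarylmethane.

**Compound list**

1 | 3,4-dibromofuran | Brc1cocc1Br | starting material
2 | 3-bromo-4-methoxyfuran | COc1cocc1Br | intermediate
3 | ethynylmagnesium bromide | C#C[Mg]Br | starting material
4 | ethyl formate | CCOC=O | starting material
5 | penta-1,4-diyn-3-ol | C#CC(O)C#C | intermediate
6 | penta-1,4-diyn-3-one | C#CC(=O)C#C | intermediate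
7 | 1-(6-bromo-5-methoxy-7-oxabicyclo[2.2.1]hepta-2,5-dien-2-yl)prop-2-yn-1-one (racemic, not isolated) | C#CC(=O)C1=CC2OC1C(Br)=C2OC | intermediate
8 | bis(6-bromo-5-methoxy-7-oxabicyclo[2.2.1]hepta-2,5-dien-2-yl)methanone (meso and racemic forms, not isolated) | O=C(C1=CC2OC1C(Br)=C2OC)C1=CC2OC1C(Br)=C2OC | intermediate
9 | bis(3-bromo-5-hydroxy-4-methoxyphenyl)methanone | O=C(c1cc(O)c(OC)c(Br)c1)c1cc(O)c(OC)c(Br)c1 | intermediate
10 | 5,5'-methylenebis(3-bromo-2-methoxyphenol) | COc1c(O)cc(Cc2cc(O)c(OC)c(Br)c2)cc1Br | intermediate
11 | 5,5'-methylenebis(3,4-dibromo-2-methoxyphenol) | COc1c(O)cc(Cc2cc(O)c(OC)c(Br)c2Br)c(Br)c1Br | intermediate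
12 | 5,5'-methylenebis(3,4-dibromobenzene-1,2-diol) | Oc1cc(Cc2cc(O)c(O)c(Br)c2Br)c(Br)c(Br)c1O | target

**Total step count:** 7.
**Longest linear sequence:** 6 steps (steps 2, 3, 4, 5, 6, 7); the furan branch is step 1 and joins at step 4.

**Steps most likely to fail**

Step 4. The cross-conjugated diynone may oligomerise, or the furan may add to it in conjugate fashion through its nucleophilic α-carbon, faster than the second cycloaddition occurs; the bromo enol ether may also be hydrolysed before the bridge opens. The fallback builds the two rings one after the other from robust mono-alkynes and avoids 6 altogether. It sets out from 2, which is heated with ethyl propiolate (toluene, 80 °C) to give ethyl 6-bromo-5-methoxy-7-oxabicyclo[2.2.1]hepta-2,5-diene-2-carboxylate F1, isomerised by TsOH in the same flask to ethyl 3-bromo-5-hydroxy-4-methoxybenzoate F2. Me3Al and MeNH(OMe)·HCl in CH2Cl2 convert the ester into the Weinreb amide 3-bromo-5-hydroxy-N,4-dimethoxy-N-methylbenzamide F3, and excess ethynylmagnesium bromide 3 (THF, 0 °C) turns this into the aryl ynone 1-(3-bromo-5-hydroxy-4-methoxyphenyl)prop-2-yn-1-one F4. A second cycloaddition of F4 with 2 gives (3-bromo-5-hydroxy-4-methoxyphenyl)(6-bromo-5-methoxy-7-oxabicyclo[2.2.1]hepta-2,5-dien-2-yl)methanone F5, which TsOH opens to 9, where the route is rejoined.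

Step 6. Bromination may fail to discriminate between C2 and C6, may run on to a third bromine per ring, or may attack the benzylic methylene by a radical path. The fallback changes the directing group to the methyl ether. It sets out from 10, which is O-methylated (MeI, K2CO3, acetone) to bis(3-bromo-4,5-dimethoxyphenyl)methane F6. Br2 in AcOH then substitutes para to the unhindered C5 methoxy group, whose methyl shields C6, to give bis(2,3-dibromo-4,5-dimethoxyphenyl)methane F7. BBr3 in CH2Cl2 removes all four methyl groups and the route is rejoined at 12.

Step 1. Mono-selectivity may be lost through a second substitution, or the furan may be debrominated or degraded under the hot basic copper conditions. The fallback fixes mono-functionalisation by stoichiometry. It sets out from 1, which undergoes bromine–lithium exchange with n-BuLi (1.0 equiv, Et2O, −78 °C) to give (4-bromofuran-3-yl)lithium F8. Trapping with 2-isopropoxy-4,4,5,5-tetramethyl-1,3,2-dioxaborolane and aq NH4Cl work-up gives 2-(4-bromofuran-3-yl)-4,4,5,5-tetramethyl-1,3,2-dioxaborolane F9. Chan–Lam etherification (Cu(OAc)2, DMAP, MeOH, O2, 4 Å molecular sieves, rt) then gives 2, where the route is rejoined.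

**Further compounds**

F1 | step 4 | ethyl 6-bromo-5-methoxy-7-oxabicyclo[2.2.1]hepta-2,5-diene-2-carboxylate | CCOC(=O)C1=CC2OC1C(Br)=C2OC
F2 | step 4 | ethyl 3-bromo-5-hydroxy-4-methoxybenzoate | CCOC(=O)c1cc(O)c(OC)c(Br)c1
F3 | step 4 | 3-bromo-5-hydroxy-N,4-dimethoxy-N-methylbenzamide | CON(C)C(=O)c1cc(O)c(OC)c(Br)c1
F4 | step 4 | 1-(3-bromo-5-hydroxy-4-methoxyphenyl)prop-2-yn-1-one | C#CC(=O)c1cc(O)c(OC)c(Br)c1
F5 | step 4 | (3-bromo-5-hydroxy-4-methoxyphenyl)(6-bromo-5-methoxy-7-oxabicyclo[2.2.1]hepta-2,5-dien-2-yl)methanone | O=C(c1cc(O)c(OC)c(Br)c1)C1=CC2OC1C(Br)=C2OC
F6 | step 6 | bis(3-bromo-4,5-dimethoxyphenyl)methane | COc1cc(Cc2cc(OC)c(OC)c(Br)c2)cc(Br)c1OC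
F7 | step 6 | bis(2,3-dibromo-4,5-dimethoxyphenyl)methane | COc1cc(Cc2cc(OC)c(OC)c(Br)c2Br)c(Br)c(Br)c1OC
F8 | step 1 | (4-bromofuran-3-yl)lithium | [Li]c1cocc1Br
F9 | step 1 | 2-(4-bromofuran-3-yl)-4,4,5,5-tetramethyl-1,3,2-dioxaborolane | CC1(C)OB(OC1(C)C)c1cocc1Br
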